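**Minutes of the meeting on the three vessels**

The meeting opened from what no step can alter, the count of substrate units: free substrate, plus 2 for each product, plus 3 for each idle adduct, must always return the charge. The following lay on the table.

| flask | substrate | time | remark |
|---|---|---|---|
| midnight | 20 mM | 25 min | a tube with plug flow, the mixed feed as stated, residence time 25 min |
| spring | 20 mM | 25 min | everything together in a closed stirred flask, run for 25 min |
| autumn | 20 mM |  | one stirred flow tank at steady state, fed with the mixture as stated, mean residence time 25 min |

    substrate + product ⇌ idle adduct, settled at all times (K1 = 19 M⁻¹)
    substrate + substrate ⇌ product (K2 = 32.9 M⁻¹, k2 = 0.202 M⁻¹ s⁻¹)

- the set-up with the highest amount of product at the outlet or at the end, in percent of the substrate put in ("none" if the first two lie within 2 percentage points) (midnight / spring / autumn / none)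
- amount of product at the outlet or at the end, in percent of the substrate put in, midnight
- amount of product at the outlet or at the end, in percent of the substrate put in, spring
- amount of product at the outlet or at the end, in percent of the substrate put in, autumn

- percent here means substrate units held: one product counts as two
- percent here means substrate units held: one idle adduct counts as three
- what is said of product includes idle adduct
- a doubled species enters its step squared and goes two at a time
- the stated concentrations are those of everything mixed, before any reaction; amounts are the same in each set-up
- in an amount of product, one idle adduct counts as one product
- run time (midnight): 25 min

I argued that this count, with both steps at balance, gives the free share of the charge. Dropping the idle adduct leaves a quadratic of strength 0.658, the equilibrium constant of the second step times the charge, and a free share of 57.1%.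

A colleague objected that the idle adduct cannot be dropped, so I fed that share back, which raised the strength to 0.872 and lowered the free share to 52.3%.

Asked whether balance is reached in time, I reckoned the relaxation half-life, the time in which a small departure from balance halves under the second step's forward and back runs together, at 0.792 min. Because that is far shorter than the run, I held that the tube of midnight, whose slices age like the closed flask of spring, ends at balance, with an amount of product, each idle adduct counted as one product, of 43.1%, and that the two tie.

For the tank of autumn I took a first-order lag: the residence time holds 21.9 relaxation lifetimes, and the tank reaches the balance value times that number over one more than that number, which gives 41.3%.

The forecast was then read: 47.4% for midnight, 47.4% for spring, 45.3% for autumn, best none, on the ground that “both sit at equilibrium with about 47% of substrate units held in product and adduct”. My figures stand lower than the forecast's, and in them each idle adduct counts as 2 units in the amount of product.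

The simulation gives 43.7% for midnight, 43.7% for spring and 41.8% for autumn, so best is none.

In midnight the relaxation half-life reads 0.789 min, short against the 25 min of the run, and the lag reckoned from my half-life takes the balance value 43.7% down to 41.8% for the tank of autumn. In a tank with 3 times the residence time the same lag gives 43.1%, and that tank stands at 43.1%.

The numbers were chosen freely, and the outcome is calculated.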